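The C40 polyene is cut on both sides of its centre, at C14–C15 and C15'–C14'. The unsubstituted trans C15=C15' ethene between the methyl-bearing C13 and C13' is supplied by a tin–boron vinyl linchpin. In one pot, zerovalent palladium first joins the stannyl end to the ring-A iodide 18 (Stille) and then, once base is added, the boryl end to the furanoid iodide 20 (Suzuki). Both partners are finished, unprotected C19 alkenyl iodides carrying all five stereocentres: the (3S,5R,6S)-trihydroxycyclohexane (ring A) tetraenyl iodide and the (3'S,5'R,8'R)-dihydrofuran-fused (rings B and C) trienyl iodide. Both are drawn from one silylated C19 diol iodide, 17.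

Key step: step 16

Remark: carotenoid locants are used in the text (ring A C1–C6, chain C7–C15; primed locants for the furanoid half, ring B C1'–C6', ring C O/C5'–C8'). TBS = tert-butyldimethylsilyl. Enynol 5 is assumed to be the pure E isomer.

Step 1
Reactants: 1 ketoisophorone (2,6,6-trimethylcyclohex-2-ene-1,4-dione)
Product: 2 (S)-phorenol, (4S)-4-hydroxy-2,6,6-trimethylcyclohex-2-en-1-one
Conditions: RuCl[(S,S)-TsDPEN](p-cymene) (0.5 mol %), i-PrOH, rt
Reagents that add atoms: none
Why: Noyori–Ikariya asymmetric transfer hydrogenation should reduce only the unhindered C4 carbonyl (the other is flanked by CMe2 and C(Me)=), and the (S,S)-ligand, with the alkenyl group in the role of the aryl group of an aryl ketone, should give the (S)-carbinol that becomes C3 and C3' (the (R,R)-catalyst is the alternative should the sense be reversed for this cyclic enedione).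

Step 2
Reactants: 2 (S)-phorenol
Product: 3 (4S)-4-[(tert-butyldimethylsilyl)oxy]-2,6,6-trimethylcyclohex-2-en-1-one
Conditions: TBSCl, imidazole, DMF, rt
Reagents that add atoms: tert-butyldimethylsilyl chloride, CC(C)(C)[Si](C)(C)Cl
Why: Standard imidazole-promoted silylation of the secondary allylic alcohol; the bulky silyl ether later steers the epoxidation and survives every basic or hydridic step up to fluoride cleavage, and no stereocentre is touched.

Step 3
Reactants: 3 silyl ether of (S)-phorenol
Product: 4 (1R,5S,6R)-5-[(tert-butyldimethylsilyl)oxy]-1,3,3-trimethyl-7-oxabicyclo[4.1.0]heptan-2-one (oxirane oxygen trans to the silyloxy group)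
Conditions: 30% aq. H2O2, benzyltrimethylammonium hydroxide (Triton B, cat.), THF, 0 °C
Reagents that add atoms: hydrogen peroxide, OO
Why: Weitz–Scheffer nucleophilic epoxidation: hydroperoxide should add to the enone β-carbon (C4) from the face opposite the adjacent C3 silyloxy group and then close onto C5, so the oxirane is trans to O3 and fixes the C5 oxygen in the R configuration (together with the temporary C4 centre).

Step 4
Reactants: 4 epoxy ketone; 5 (E)-3-methylpent-2-en-4-yn-1-ol
Product: 7 (1R,2R,5S,6R)-5-[(tert-butyldimethylsilyl)oxy]-2-[(3E)-5-hydroxy-3-methylpent-3-en-1-yn-1-yl]-1,3,3-trimethyl-7-oxabicyclo[4.1.0]heptan-2-ol, via dilithio enynol 6 (not isolated)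
Conditions: 5 (1.5 equiv), n-BuLi (3.0 equiv), THF, −78 to 0 °C; then 4, −78 °C to rt; H2O
Reagents that add atoms: none
Why: 1,2-Addition of a lithium acetylide to a non-enolisable ketone: in the half-chair with the silyloxy group pseudoequatorial the alkynyl group should enter axially on the face opposite both the oxirane oxygen and the axial C1 methyl, which places the new 6-OH cis to the C5 oxygen as required for the 5,6-cis-diol.

Step 5
Reactants: 7 alkynyl epoxy diol
Product: 8 (2E)-5-[(1R,2R,4S)-4-[(tert-butyldimethylsilyl)oxy]-1,2-dihydroxy-2,6,6-trimethylcyclohexyl]-3-methylpent-2-en-4-yn-1-ol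
Conditions: LiEt3BH (5 equiv), THF, 0 °C to rt; H2O
Reagents that add atoms: none
Why: SN2 epoxide opening by LiEt3BH (Super-Hydride reduction): hydride should attack the only accessible oxirane carbon, the secondary C4, trans-diaxially, leaving the C5–O bond and its configuration intact and revealing the tertiary 5-OH cis to 6-OH; alkyne and silyl ether are inert to this reagent.

Step 6
Reactants: 8 alkynyl triol
Product: 9 (2E,4E)-5-[(1S,2R,4S)-4-[(tert-butyldimethylsilyl)oxy]-1,2-dihydroxy-2,6,6-trimethylcyclohexyl]-3-methylpenta-2,4-dien-1-ol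
Conditions: NaAlH2(OCH2CH2OMe)2 (Red-Al, 4 equiv), THF, 0 °C to rt; aq. potassium sodium tartrate
Reagents that add atoms: none
Why: Hydroxyl-directed trans-hydroalumination of the propargylic alkyne (delivery from the C6 alkoxyaluminate) followed by protonolysis should give the 7E alkene only, as in the classical reduction of tertiary ring propargylic alcohols carrying this enynol side chain; no stereocentre changes.

Step 7
Reactants: 9 dienyl triol
Product: 10 (2E,4E)-5-[(1S,2R,4S)-4-[(tert-butyldimethylsilyl)oxy]-1,2-dihydroxy-2,6,6-trimethylcyclohexyl]-3-methylpenta-2,4-dienal (C15 aldehyde)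
Conditions: activated MnO2 (excess), CH2Cl2, rt, dark
Reagents that add atoms: none
Why: Chemoselective MnO2 oxidation of the primary dienylic alcohol to the dienal; the two tertiary hydroxyls and the silyl ether cannot be oxidised and the neutral conditions spare the acid-labile allylic diol.

Step 8
Reactants: 11 propargyl alcohol (prop-2-yn-1-ol)
Product: 13 (E)-3-iodo-2-methylprop-2-en-1-ol, via alkenylalane 12 (not isolated)
Conditions: AlMe3 (3 equiv), Cp2ZrCl2 (0.25 equiv), CH2Cl2, 0 °C to rt; then I2, THF, −30 to 0 °C
Reagents that add atoms: trimethylaluminium, C[Al](C)C; iodine, II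
Why: Negishi zirconium-catalysed carboalumination adds methyl and aluminium syn across the alkyne (methyl to the internal carbon) and iodinolysis of the C–Al bond proceeds with retention, fixing on a simple substrate the E trisubstituted iodoalkene that becomes C13=C14 and C13'=C14'.

Step 9
Reactants: 13 (E)-3-iodo-2-methylprop-2-en-1-ol
Product: 14 (E)-3-bromo-1-iodo-2-methylprop-1-ene
Conditions: PBr3 (0.4 equiv), Et2O, 0 °C
Reagents that add atoms: phosphorus tribromide, BrP(Br)Br
Why: SN2 bromination of the primary allylic alcohol with PBr3; the vinyl iodide and the alkene geometry are not affected.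

Step 10
Reactants: 14 (E)-3-bromo-1-iodo-2-methylprop-1-ene
Product: 15 diethyl [(2E)-3-iodo-2-methylprop-2-en-1-yl]phosphonate
Conditions: P(OEt)3 (neat), 120 °C
Reagents that add atoms: triethyl phosphite, CCOP(OCC)OCC
Why: Michaelis–Arbuzov reaction at the sp3 allylic bromide; the sp2 C–I bond does not react with a phosphite in the absence of a transition-metal catalyst, so the E iodoalkene is retained.

Step 11
Reactants: 10 C15 aldehyde; 15 iodoallyl phosphonate
Product: 17 (1S,2R,4S)-4-[(tert-butyldimethylsilyl)oxy]-1-[(1E,3E,5E,7E)-8-iodo-3,7-dimethylocta-1,3,5,7-tetraen-1-yl]-2,6,6-trimethylcyclohexane-1,2-diol, via lithiated phosphonate 16 (not isolated)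
Conditions: 15 (3 equiv), LiN(SiMe3)2 (3 equiv), THF, −78 °C; then 10, −78 to 0 °C, dark
Reagents that add atoms: none
Why: Horner–Wadsworth–Emmons olefination of the enal with the α-lithiated allylic phosphonate should form C11=C12 with E selectivity, an amide base (no alkyllithium) avoiding iodine–lithium exchange and the excess anion covering the two free tertiary hydroxyls; no stereocentre is touched.

Step 12
Reactants: 17 silylated C19 diol iodide
Product: 18 ring-A C19 tetraenyl iodide, (1S,2R,4S)-1-[(1E,3E,5E,7E)-8-iodo-3,7-dimethylocta-1,3,5,7-tetraen-1-yl]-2,6,6-trimethylcyclohexane-1,2,4-triol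
Conditions: Bu4NF, THF, 0 °C to rt, dark
Reagents that add atoms: none
Why: Fluoride-induced cleavage of the secondary silyl ether under basic, non-acidic conditions, which the iodotetraene and the acid-sensitive 3,5,6-triol tolerate; no stereocentre is touched.

Step 13
Reactants: 17 silylated C19 diol iodide
Product: 19 (2R,6S,7aR)-6-[(tert-butyldimethylsilyl)oxy]-2-[(2E,4E,6E)-7-iodo-6-methylhepta-2,4,6-trien-2-yl]-4,4,7a-trimethyl-2,4,5,6,7,7a-hexahydro-1-benzofuran
Conditions: camphorsulfonic acid (10 mol %), CH2Cl2, 4 Å molecular sieves, −20 to 0 °C, dark; Et3N quench; chromatography on Et3N-deactivated silica to remove the C8' epimer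
Reagents that add atoms: none
Why: Acid-catalysed dehydrative cyclisation (intramolecular SN1' etherification, the diol counterpart of the epoxide–furanoid rearrangement of carotenoid 5,6-epoxides): ionisation of the tertiary allylic 6-OH gives a cation delocalised from C6 to C14 that the cis 5-OH captures at C8 to close the 2,5-dihydrofuran (ring C) with C5 untouched, suprafacial closure of the 7E,s-cis cation giving the 8R epimer (polyene trans to the C5 methyl) while any 8S epimer formed after C7–C8 rotation is separated and re-equilibrated under the same acid, and the silyl ether keeps O3 from bridging to C6.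

Step 14
Reactants: 19 silylated furanoid C19 iodide
Product: 20 furanoid C19 iodide, (2R,6S,7aR)-2-[(2E,4E,6E)-7-iodo-6-methylhepta-2,4,6-trien-2-yl]-4,4,7a-trimethyl-2,4,5,6,7,7a-hexahydro-1-benzofuran-6-ol
Conditions: Bu4NF, THF, 0 °C to rt, dark
Reagents that add atoms: none
Why: Fluoride desilylation as in step 12; the dihydrofuran ring is stable to base and C8' cannot epimerise without acid.

Step 15
Reactants: 21 ethynylboronic acid pinacol ester; 22 tributyltin hydride
Product: 23 (E)-2-(tributylstannyl)vinylboronic acid pinacol ester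
Conditions: AIBN (cat.), toluene, 80 °C
Reagents that add atoms: none
Why: Radical-chain hydrostannation of the terminal alkyne: the stannyl radical adds to the unsubstituted carbon and reversible addition–elimination equilibrates the product to the thermodynamically preferred E 1-boryl-2-stannylethene, a known way to this tin–boron linchpin.

Step 16
Reactants: 18 ring-A C19 tetraenyl iodide; 23 tin–boron ethene linchpin; 20 furanoid C19 iodide
Product: 25 CNP0210286.4 (target; (3S,5R,6S,3'S,5'R,8'R)-5',8'-epoxy-5,6,5',8'-tetrahydro-β,β-carotene-3,5,6,3'-tetrol), via C21 pentaenyl boronate 24 (not isolated)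
Conditions: Pd(PPh3)4 (10 mol %), 18, 23 (1.05 equiv), degassed DMF, 50 °C, dark; then 20 (1.0 equiv), degassed 2 M aq. KOH (3 equiv), THF, rt
Reagents that add atoms: none
Why: Oxidative addition of zerovalent palladium into the C14–I bond of 18, transmetalation from the tributylstannyl terminus of 23 under neutral conditions and reductive elimination form C14–C15 and leave the pinacol boronate untouched, giving 24. Hydroxide then turns the boronate into its ate complex, which transmetalates to the alkenylpalladium iodide formed from 20 and, after reductive elimination, closes C15'–C14'. The closest precedent is the one-pot Stille/Suzuki–Miyaura use of tin–boron alkene and diene linchpins in polyene synthesis, together with Stille assembly of carotenoids from alkenyl iodides. No ring is closed and no stereocentre is formed; every C=C geometry is carried over because each elementary step is stereoretentive at sp2 carbon. The selectivity needed is between the two metal termini: tin transfers without base whereas boron needs base, so the order of addition fixes which half goes to which end and excludes statistical homodimers. The free hydroxyls, the acid-sensitive triol and the furanoid ring meet only neutral or basic media.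

Compound list
1 | ketoisophorone (2,6,6-trimethylcyclohex-2-ene-1,4-dione) | CC1=CC(=O)CC(C)(C)C1=O | starting material
2 | (4S)-4-hydroxy-2,6,6-trimethylcyclohex-2-en-1-one ((S)-phorenol) | CC1=C[C@@H](O)CC(C)(C)C1=O | intermediate
3 | (4S)-4-[(tert-butyldimethylsilyl)oxy]-2,6,6-trimethylcyclohex-2-en-1-one | CC1=C[C@@H](O[Si](C)(C)C(C)(C)C)CC(C)(C)C1=O | intermediate
4 | (1R,5S,6R)-5-[(tert-butyldimethylsilyl)oxy]-1,3,3-trimethyl-7-oxabicyclo[4.1.0]heptan-2-one | O=C1C(C)(C)C[C@H](O[Si](C)(C)C(C)(C)C)[C@H]2O[C@@]12C | intermediate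
5 | (E)-3-methylpent-2-en-4-yn-1-ol | C#C/C(C)=C/CO | starting material
6 | O,C-dilithio derivative of 5 (lithium alkoxide and lithium acetylide) | [Li]C#C/C(C)=C/CO[Li] | intermediate
7 | (1R,2R,5S,6R)-5-[(tert-butyldimethylsilyl)oxy]-2-[(3E)-5-hydroxy-3-methylpent-3-en-1-yn-1-yl]-1,3,3-trimethyl-7-oxabicyclo[4.1.0]heptan-2-ol (2-OH cis to the oxirane oxygen) | OC/C=C(C)/C#C[C@]1(O)C(C)(C)C[C@H](O[Si](C)(C)C(C)(C)C)[C@H]2O[C@@]12C | intermediate
8 | (2E)-5-[(1R,2R,4S)-4-[(tert-butyldimethylsilyl)oxy]-1,2-dihydroxy-2,6,6-trimethylcyclohexyl]-3-methylpent-2-en-4-yn-1-ol (cis-diol) | OC/C=C(C)/C#C[C@]1(O)C(C)(C)C[C@H](O[Si](C)(C)C(C)(C)C)C[C@@]1(C)O | intermediate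
9 | (2E,4E)-5-[(1S,2R,4S)-4-[(tert-butyldimethylsilyl)oxy]-1,2-dihydroxy-2,6,6-trimethylcyclohexyl]-3-methylpenta-2,4-dien-1-ol | OC/C=C(C)/C=C/[C@]1(O)C(C)(C)C[C@H](O[Si](C)(C)C(C)(C)C)C[C@@]1(C)O | intermediate
10 | (2E,4E)-5-[(1S,2R,4S)-4-[(tert-butyldimethylsilyl)oxy]-1,2-dihydroxy-2,6,6-trimethylcyclohexyl]-3-methylpenta-2,4-dienal | O=C/C=C(C)/C=C/[C@]1(O)C(C)(C)C[C@H](O[Si](C)(C)C(C)(C)C)C[C@@]1(C)O | intermediate
11 | propargyl alcohol (prop-2-yn-1-ol) | C#CCO | starting material
12 | dimethyl[(1E)-3-(dimethylalumanyloxy)-2-methylprop-1-en-1-yl]alumane | C/C(CO[Al](C)C)=C\[Al](C)C | intermediate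
13 | (E)-3-iodo-2-methylprop-2-en-1-ol | C/C(CO)=C\I | intermediate
14 | (E)-3-bromo-1-iodo-2-methylprop-1-ene | C/C(CBr)=C\I | intermediate
15 | diethyl [(2E)-3-iodo-2-methylprop-2-en-1-yl]phosphonate | CCOP(=O)(OCC)C/C(C)=C/I | intermediate
16 | α-lithiated 15 (lithium phosphonate carbanion) | [Li+].CCOP(=O)(OCC)[CH-]/C(C)=C/I | intermediate
17 | (1S,2R,4S)-4-[(tert-butyldimethylsilyl)oxy]-1-[(1E,3E,5E,7E)-8-iodo-3,7-dimethylocta-1,3,5,7-tetraen-1-yl]-2,6,6-trimethylcyclohexane-1,2-diol (O3-silyl ether of 18) | CC(/C=C/C=C(C)/C=C/[C@]1(O)C(C)(C)C[C@H](O[Si](C)(C)C(C)(C)C)C[C@@]1(C)O)=C\I | intermediate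
18 | ring-A C19 tetraenyl iodide, (1S,2R,4S)-1-[(1E,3E,5E,7E)-8-iodo-3,7-dimethylocta-1,3,5,7-tetraen-1-yl]-2,6,6-trimethylcyclohexane-1,2,4-triol | CC(/C=C/C=C(C)/C=C/[C@]1(O)C(C)(C)C[C@H](O)C[C@@]1(C)O)=C\I | intermediate
19 | (2R,6S,7aR)-6-[(tert-butyldimethylsilyl)oxy]-2-[(2E,4E,6E)-7-iodo-6-methylhepta-2,4,6-trien-2-yl]-4,4,7a-trimethyl-2,4,5,6,7,7a-hexahydro-1-benzofuran | I/C=C(C)/C=C/C=C(\C)[C@H]1C=C2C(C)(C)C[C@H](O[Si](C)(C)C(C)(C)C)C[C@@]2(C)O1 | intermediate
20 | furanoid C19 iodide, (2R,6S,7aR)-2-[(2E,4E,6E)-7-iodo-6-methylhepta-2,4,6-trien-2-yl]-4,4,7a-trimethyl-2,4,5,6,7,7a-hexahydro-1-benzofuran-6-ol | I/C=C(C)/C=C/C=C(\C)[C@H]1C=C2C(C)(C)C[C@H](O)C[C@@]2(C)O1 | intermediate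
21 | ethynylboronic acid pinacol ester | C#CB1OC(C)(C)C(C)(C)O1 | starting material
22 | tributyltin hydride | CCCC[SnH](CCCC)CCCC | starting material
23 | (E)-2-(tributylstannyl)vinylboronic acid pinacol ester | CCCC[Sn](CCCC)(CCCC)/C=C/B1OC(C)(C)C(C)(C)O1 | intermediate
24 | (1S,2R,4S)-1-[(1E,3E,5E,7E,9E)-3,7-dimethyl-10-(4,4,5,5-tetramethyl-1,3,2-dioxaborolan-2-yl)deca-1,3,5,7,9-pentaen-1-yl]-2,6,6-trimethylcyclohexane-1,2,4-triol | CC(/C=C/C=C(C)/C=C/[C@]1(O)C(C)(C)C[C@H](O)C[C@@]1(C)O)=C\C=C\B1OC(C)(C)C(C)(C)O1 | intermediate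
25 | CNP0210286.4, (3S,5R,6S,3'S,5'R,8'R)-5',8'-epoxy-5,6,5',8'-tetrahydro-β,β-carotene-3,5,6,3'-tetrol | CC(/C=C/C=C(C)/C=C/[C@]1(O)C(C)(C)C[C@H](O)C[C@@]1(C)O)=C\C=C\C=C(C)\C=C\C=C(/C)[C@H]1C=C2C(C)(C)C[C@H](O)C[C@@]2(C)O1 | target

Total step count: 16. Longest linear sequence: 11 steps (1–7, 11, 13, 14, 16) from ketoisophorone.

Steps most likely to fail

Step 13. After ionisation at C6 the long cation may be trapped at C8 from either face once the C7–C8 bond rotates. It may also lose a proton from the C9 or C13 methyl group (retro-type dehydration), scramble the E geometry of the iodotetraene, or be intercepted by the silylated O3. The fallback closes ring C before the polyene is lengthened. It sets out from 9: the same camphorsulfonic acid cyclodehydration on the shorter dienyl system should give the C15 furanoid alcohol F1, whose C8 epimers are separated and recycled at this small, iodine-free stage. MnO2 oxidation should then give the furanoid enal F2, and Horner–Wadsworth–Emmons reaction of F2 with 16 should come back to the route at 19. The ring-A branch is unchanged.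

Step 16. With both metals in one pot, the linchpin may suffer protodestannylation or premature loss of the boronate, tin-to-palladium transfer at the trisubstituted alkenylpalladium may be sluggish, and the growing polyene may drift in E/Z geometry. The fallback uses two separate Stille couplings on commercial (E)-1,2-bis(tributylstannyl)ethene. It sets out from 18: coupling with an excess of the distannane (Pd2(dba)3, AsPh3, NMP, rt, dark) should give the isolable C21 pentaenylstannane F3. A second Stille coupling of F3 with 20 under the same conditions should come back to the route at 25.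

Step 5. Hydride delivery to C4 may be slow or misdirected, because the trajectory runs syn-axial to the C6 alkynyl group and next to the C3 silyl ether, so that silyl migration or reduction of the enyne could compete.

Further compounds
F1 | step 13 | (2E)-3-[(2R,6S,7aR)-6-[(tert-butyldimethylsilyl)oxy]-4,4,7a-trimethyl-2,4,5,6,7,7a-hexahydro-1-benzofuran-2-yl]but-2-en-1-ol | OC/C=C(\C)[C@H]1C=C2C(C)(C)C[C@H](O[Si](C)(C)C(C)(C)C)C[C@@]2(C)O1
F2 | step 13 | (2E)-3-[(2R,6S,7aR)-6-[(tert-butyldimethylsilyl)oxy]-4,4,7a-trimethyl-2,4,5,6,7,7a-hexahydro-1-benzofuran-2-yl]but-2-enal | O=C/C=C(\C)[C@H]1C=C2C(C)(C)C[C@H](O[Si](C)(C)C(C)(C)C)C[C@@]2(C)O1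
F3 | step 16 | (1S,2R,4S)-1-[(1E,3E,5E,7E,9E)-3,7-dimethyl-10-(tributylstannyl)deca-1,3,5,7,9-pentaen-1-yl]-2,6,6-trimethylcyclohexane-1,2,4-triol | CC(/C=C/C=C(C)/C=C/[C@]1(O)C(C)(C)C[C@H](O)C[C@@]1(C)O)=C\C=C\[Sn](CCCC)(CCCC)CCCC
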